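**Plan**

- Numbering: ring A is C1 (quaternary, carries C12H2OAc), C2H2, C3 (OH), C4 (OAc), C5 (Me2), C6 (apex); the cage is C7H2, C8H, C9H, C10 (C–Me), C11 (CHOAc), with C8–C9–C10 the cyclopropane.
- Feature used: C6–C7–C8–C9–C10–C11 are the six carbons of an ortho-cresol ring (oxygen on C11, methyl on C10) spiro-joined to ring A at C6, and C1 spans C6 and C9 as a one-carbon bridge.
- Retrosynthesis cuts, in this order: the cyclopropane bond C8–C10 (enolate alkylation), the bridge bond C1–C9 (intramolecular Michael addition), C1–C6 (dearomatising phenolate alkylation), C2–C3 (allylation) and the aryl bond C5–C6 (hydroarylation).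
- Forward: the C5–C4–C3–C2–C1–C12 chain is grown on 4-methoxy-2-methylphenol, ring A closes with dearomatisation to the spiro enedione, the bicyclo[2.2.1]heptane closes in the key step, and the cyclopropane closes last.
- Stereochemistry: C4 by asymmetric enolate hydroxylation; C3 by 1,2-induction; C6 in the dearomatising closure; C1 and C9 in the key step under a lactol tether from the C3 hydroxyl; C8 by endo hydride delivery then inversion; C11 by acetate capture of a cyclopropylcarbinyl cation.

Key step: step 11

Assumption: C1 (next to the aldehyde, compounds 13–14) and C10 (next to the C11 ketone, compounds 16–20) epimerise by enolisation; a configuration drawn there is the expected resting epimer, and both centres become fixed only in steps 11 and 16.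

Convention: in the bicyclo[2.2.1]heptane of 16–20, exo is the face turned to the one-carbon bridge C1, endo the face turned to the opposite two-carbon bridge.

**Route**

Step 1
Reactants: 1 4-methoxy-2-methylphenol; 2 3-methylbut-2-enoic acid
Product: 3 6-methoxy-4,4,8-trimethylchroman-2-one
Conditions: MeSO3H, 70 °C
Reagents that add atoms: none
Why: Acid-mediated Friedel–Crafts hydroarylation with lactonisation, the standard entry to 4,4-dimethylchroman-2-ones; the only free position ortho to the phenol oxygen is the future C6, so the aryl–C5 bond, the gem-dimethyl group and the C11 oxygen are put in place together.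

Step 2
Reactants: 3 6-methoxy-4,4,8-trimethylchroman-2-one
Product: 4 (3R)-3-hydroxy-6-methoxy-4,4,8-trimethylchroman-2-one
Conditions: KN(SiMe3)2, THF, −78 °C; then the appropriate (camphorsulfonyl)oxaziridine enantiomer, −78 °C
Reagents that add atoms: (camphorsulfonyl)oxaziridine, CC1(C)C2CCC13CS(=O)(=O)N4OC34C2
Why: Enolate hydroxylation with a chiral N-sulfonyloxaziridine, in which the flat and unbiased lactone enolate leaves the choice of face to the reagent; the reagent enantiomer is chosen to give the 3R alcohol (C4 of the target), its sense would be confirmed on 4, and the enantiomeric purity can be raised by crystallisation.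

Step 3
Reactants: 4 (3R)-3-hydroxy-6-methoxy-4,4,8-trimethylchroman-2-one
Product: 5 (3R)-3-[(tert-butyldimethylsilyl)oxy]-6-methoxy-4,4,8-trimethylchroman-2-one
Conditions: tBuMe2SiOTf, 2,6-lutidine, CH2Cl2, 0 °C
Reagents that add atoms: tert-butyldimethylsilyl trifluoromethanesulfonate, CC(C)(C)[Si](C)(C)OS(=O)(=O)C(F)(F)F
Why: Silylation of a hindered secondary alcohol with a silyl triflate, giving a bulky non-chelating ether that is kept to step 19 and later steers both the allylation and the choice of ring-A chair.

Step 4
Reactants: 5 (3R)-3-[(tert-butyldimethylsilyl)oxy]-6-methoxy-4,4,8-trimethylchroman-2-one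
Product: 6 (3R)-3-[(tert-butyldimethylsilyl)oxy]-6-methoxy-4,4,8-trimethylchroman-2-ol (lactol)
Conditions: iBu2AlH, toluene, −78 °C
Reagents that add atoms: none
Why: Partial reduction of a lactone to the lactol, the tetrahedral aluminium acetal surviving at low temperature until work-up.

Step 5
Reactants: 6 (3R)-3-[(tert-butyldimethylsilyl)oxy]-6-methoxy-4,4,8-trimethylchroman-2-ol; 7 allylmagnesium bromide
Product: 8 (3R,4S)-3-[(tert-butyldimethylsilyl)oxy]-2-(2-hydroxy-5-methoxy-3-methylphenyl)-2-methylhept-6-en-4-ol
Conditions: CH2=CHCH2MgBr (3 equiv), Et2O/THF, −78 → 0 °C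
Reagents that add atoms: none
Why: Grignard addition to the lactol in its open aldehyde form under 1,2-induction of the polar Felkin–Anh type, the non-chelating silyloxy bond lying opposed to the carbonyl and the nucleophile passing the α-hydrogen away from the tertiary aryl-bearing carbon, which gives the 3,4-anti diol pattern that becomes the cis-diol of ring A (C3 S, C4 R in the target numbering).

Step 6
Reactants: 8 (3R,4S)-3-[(tert-butyldimethylsilyl)oxy]-2-(2-hydroxy-5-methoxy-3-methylphenyl)-2-methylhept-6-en-4-ol
Product: 9 bis(triethylsilyl) ether of 8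
Conditions: Et3SiOTf (2.5 equiv), 2,6-lutidine, CH2Cl2, −78 → 0 °C
Reagents that add atoms: triethylsilyl trifluoromethanesulfonate, CC[Si](CC)(CC)OS(=O)(=O)C(F)(F)F
Why: Double silylation with a silyl triflate, in which the aryl silyl ether shields the electron-rich phenol from the peracid and is later the one cleaved by alkoxide, while the C3 silyl ether is later the one cleaved by acid.

Step 7
Reactants: 9 bis(triethylsilyl) ether of 8
Product: 10 terminal epoxide of 9
Conditions: mCPBA, NaHCO3, CH2Cl2, 0 °C → rt
Reagents that add atoms: 3-chloroperoxybenzoic acid, OOC(=O)c1cccc(Cl)c1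
Why: Prilezhaev epoxidation of the only alkene, in which the new centre C1 forms as both epimers; this is accepted because C1 is flattened in the enamine of step 11.

Step 8
Reactants: 10 terminal epoxide of 9
Product: 12 spirodienone alcohol, via potassium phenolate 11 (not isolated)
Conditions: KOtBu (2.2 equiv), tBuOH/THF, 0 → 60 °C
Reagents that add atoms: none
Why: Intramolecular alkylative dearomatisation of a phenolate, in which tert-butoxide cleaves the aryl silyl ether and the ortho carbon C6 opens the epoxide at C1 through a 6-exo-tet chair (O-alkylation would need an eight-membered ring); the phenolate oxygen should take the equatorial-type site because the other ortho substituent must point under the forming ring, and the C3 silyloxy group should stay equatorial to avoid a 1,3-diaxial clash with a C5 methyl, which together place the C11 carbonyl trans to the two ring-A oxygens.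

Step 9
Reactants: 12 spirodienone alcohol
Product: 13 spirodienone aldehyde
Conditions: Dess–Martin periodinane, NaHCO3, CH2Cl2, 0 °C → rt
Reagents that add atoms: none
Why: Periodinane oxidation of the primary alcohol under buffered conditions that leave the enol ether, the dienone and both silyl ethers alone, run before the C3 hydroxyl is freed so that no lactone can form.

Step 10
Reactants: 13 spirodienone aldehyde
Product: 14 hydroxy aldehyde enedione
Conditions: 1 M HCl (aq), THF, 0 °C → rt
Reagents that add atoms: water, O
Why: Acid hydrolysis of the methyl enol ether to the C8 ketone, which unveils the 2-ene-1,4-dione, with loss of the triethylsilyl ether in the same operation while the hindered tert-butyldimethylsilyl ether at C4 survives; the freed C3 hydroxyl can close onto the aldehyde as a lactol.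

Step 11
Reactants: 14 hydroxy aldehyde enedione
Product: 16 bridged diketone hydroxy aldehyde, via pyrrolidine enamine 15 (not isolated)
Conditions: pyrrolidine (0.3 equiv), AcOH (0.3 equiv), CHCl3, rt → 40 °C; aqueous work-up
Reagents that add atoms: none
Why: Proposed new method: pyrrolidine condenses with the open aldehyde form of 14 to the enamine 15, whose C1 adds to C9, the β-carbon of the C11 enone that is further activated by the C8 carbonyl, and hydrolysis of the iminium returns the aldehyde; the closest known reaction is the amine-catalysed intramolecular Michael addition of aldehydes to enones, which has not been shown for an α-branched donor closing a bicyclo[2.2.1]heptane. The ring closes 5-exo-trig through C1–C6–C7–C8–C9, and the strain of the new bicycle should be paid for by the loss of the cross-conjugated enedione. C1 is set by which chair of ring A reacts: the C3 hydroxyl, 1,3-diaxial to the formyl carbon, holds that carbon as lactol or N,O-acetal in the chair with C11 axial and the C4 silyloxy group equatorial, so the enamine bonds on the face that leaves C12 over C7–C8 and C2 over C10–C11, and only this product can return to the lactol. C9 follows from the bridge, and C10 should be protonated on its exo face to give the endo-methyl epimer, which remains labile. The step needs bond formation at C9 only, which the geometry secures because C1 cannot reach C10 without a four-membered ring, and it needs the enamine to form at the aldehyde, which the two hindered ketones ensure.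

Step 12
Reactants: 16 bridged diketone hydroxy aldehyde
Product: 17 bridged diketone diol
Conditions: NaBH4, MeOH, −40 → 0 °C
Reagents that add atoms: none
Why: Borohydride reduction of the aldehyde through its open form, chemoselective because both ketones are shielded on either face (C8 by the C12 arm and the endo C10 methyl, C11 by C2 and the quaternary C6); it also removes the carbonyl that could drive a retro-Michael opening in the later basic steps.

Step 13
Reactants: 17 bridged diketone diol
Product: 18 bis(triethylsilyl) ether of 17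
Conditions: Et3SiOTf (3 equiv), 2,6-lutidine, CH2Cl2, 0 °C → rt
Reagents that add atoms: triethylsilyl trifluoromethanesulfonate, CC[Si](CC)(CC)OS(=O)(=O)C(F)(F)F
Why: Silyl triflate silylation of the primary C12 hydroxyl and of the hindered axial C3 hydroxyl, so that only the C8 hydroxyl made in step 14 is sulfonylated in step 15.

Step 14
Reactants: 18 bis(triethylsilyl) ether of 17
Product: 19 C8 exo-alcohol
Conditions: K[HB(sBu)3] (1.2 equiv), KOtBu (0.2 equiv), THF, −40 → 0 °C; then H2O
Reagents that add atoms: none
Why: Trialkylborohydride reduction under dynamic kinetic resolution: in 18 the endo C10 methyl and the C12 arm over C7–C8 close both faces of the C8 carbonyl, so only the minor C10 epimer fed in by the catalytic alkoxide through the C11 enolate (methyl exo, endo face open) is reduced, and the bulky hydride attacks C8 from the endo face as in the reduction of camphor to isoborneol, giving the exo alcohol while the C11 carbonyl next to the quaternary C6 is left.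

Step 15
Reactants: 19 C8 exo-alcohol
Product: 20 C8 exo-methanesulfonate
Conditions: MsCl, Et3N, CH2Cl2, −20 °C
Reagents that add atoms: methanesulfonyl chloride, CS(=O)(=O)Cl
Why: Sulfonylation through the sulfene, which tolerates the hindered alcohol and retains its configuration, so the leaving group sits exo at C8.

Step 16
Reactants: 20 C8 exo-methanesulfonate
Product: 21 cyclopropyl ketone
Conditions: KOtBu (1.5 equiv), THF/tBuOH, 0 °C → rt
Reagents that add atoms: none
Why: Intramolecular enolate alkylation (3-exo-tet, γ-sulfonyloxy ketone to cyclopropyl ketone): the C11 ketone can enolise only toward C10, whose endo lobe lies behind the exo C8–O bond, so displacement with inversion at C8 closes the cyclopropane and leaves the methyl on C10 whatever the C10 configuration was before enolisation.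

Step 17
Reactants: 21 cyclopropyl ketone
Product: 22 C11 carbinol
Conditions: LiAlH4, Et2O, 0 °C
Reagents that add atoms: none
Why: Hydride reduction of the hindered cyclopropyl ketone, in which hydride should enter from the open face of C11 that looks toward C7 and so place the hydroxyl on the C2 side; this is the wrong epimer but is corrected in step 18, where either epimer serves, and dissolving-metal conditions are avoided because the ketyl would open the cyclopropane.

Step 18
Reactants: 22 C11 carbinol
Product: 24 C11 acetate, via C11 methanesulfonate 23 (not isolated)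
Conditions: (MeSO2)2O, iPr2NEt, CH2Cl2, −40 °C; then Bu4NOAc, MeCN, −40 °C → rt
Reagents that add atoms: tetrabutylammonium acetate, CC(=O)[O-].CCCC[N+](CCCC)(CCCC)CCCC
Why: Solvolytic substitution of a cyclopropylcarbinyl sulfonate: the methanesulfonate ionises with help from the cyclopropane to a 3-nortricyclyl-type cation that cannot eliminate (C6 and C10 carry no hydrogen), and acetate should enter from the only open face, the one toward C7, giving the C11 acetate of the target with inversion of the major carbinol epimer and convergence of the minor one.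

Step 19
Reactants: 24 C11 acetate
Product: 25 triol monoacetate
Conditions: HF (48% aq), MeCN, 0 °C → rt
Reagents that add atoms: none
Why: Acidic fluoride desilylation of the three silyl ethers under conditions that should neither hydrolyse nor move the C11 acetate.

Step 20
Reactants: 25 triol monoacetate
Product: 26 CNP0111873.1
Conditions: Ac2O (2.5 equiv), pyridine, DMAP (cat.), CH2Cl2, 0 °C → rt
Reagents that add atoms: acetic anhydride, CC(=O)OC(C)=O
Why: Selective acetylation, in which the primary C12 hydroxyl and the equatorial C4 hydroxyl react whereas the axial C3 hydroxyl, flanked by two 1,3-diaxial carbon substituents (C12 and a C5 methyl) as in an 11β-hydroxy steroid, should stay free, so the free hydroxyl of the target needs no protecting group.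

**Compound list**

1 | 4-methoxy-2-methylphenol | Cc1cc(OC)ccc1O | starting material
2 | 3-methylbut-2-enoic acid | CC(C)=CC(=O)O | starting material
3 | 6-methoxy-4,4,8-trimethylchroman-2-one | O=C1CC(C)(C)c2cc(OC)cc(C)c2O1 | intermediate
4 | (3R)-3-hydroxy-6-methoxy-4,4,8-trimethylchroman-2-one | O=C1[C@H](O)C(C)(C)c2cc(OC)cc(C)c2O1 | intermediate
5 | (3R)-3-[(tert-butyldimethylsilyl)oxy]-6-methoxy-4,4,8-trimethylchroman-2-one | O=C1[C@H](O[Si](C)(C)C(C)(C)C)C(C)(C)c2cc(OC)cc(C)c2O1 | intermediate
6 | (3R)-3-[(tert-butyldimethylsilyl)oxy]-6-methoxy-4,4,8-trimethylchroman-2-ol, lactol, both anomers | OC1[C@H](O[Si](C)(C)C(C)(C)C)C(C)(C)c2cc(OC)cc(C)c2O1 | intermediate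
7 | allylmagnesium bromide | C=CC[Mg]Br | starting material
8 | (3R,4S)-3-[(tert-butyldimethylsilyl)oxy]-2-(2-hydroxy-5-methoxy-3-methylphenyl)-2-methylhept-6-en-4-ol | C=CC[C@H](O)[C@H](O[Si](C)(C)C(C)(C)C)C(C)(C)c1cc(OC)cc(C)c1O | intermediate
9 | bis(triethylsilyl) ether of 8 (phenol oxygen and the carbinol that becomes C3) | C=CC[C@H](O[Si](CC)(CC)CC)[C@H](O[Si](C)(C)C(C)(C)C)C(C)(C)c1cc(OC)cc(C)c1O[Si](CC)(CC)CC | intermediate
10 | terminal epoxide of 9, both epimers at the oxirane CH (C1) | C1OC1C[C@H](O[Si](CC)(CC)CC)[C@H](O[Si](C)(C)C(C)(C)C)C(C)(C)c2cc(OC)cc(C)c2O[Si](CC)(CC)CC | intermediate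
11 | potassium phenolate of 10 after loss of the aryl triethylsilyl group | C1OC1C[C@H](O[Si](CC)(CC)CC)[C@H](O[Si](C)(C)C(C)(C)C)C(C)(C)c2cc(OC)cc(C)c2[O-].[K+] | intermediate (not isolated)
12 | spirodienone alcohol: ring A (C1–CH2OH both epimers, C3 S OSiEt3, C4 R OSitBuMe2, C5 Me2) spiro at C6 to 4-methoxy-2-methylcyclohexa-2,4-dien-1-one, C11 carbonyl trans to the two silyloxy groups | OCC1C[C@H](O[Si](CC)(CC)CC)[C@H](O[Si](C)(C)C(C)(C)C)C(C)(C)[C@@]12C(=O)C(C)=CC(OC)=C2 | intermediate
13 | spirodienone aldehyde (C12 formyl on C1, both C1 epimers) | O=CC1C[C@H](O[Si](CC)(CC)CC)[C@H](O[Si](C)(C)C(C)(C)C)C(C)(C)[C@@]12C(=O)C(C)=CC(OC)=C2 | intermediate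
14 | hydroxy aldehyde enedione, key-step precursor: spiro 2-methylcyclohex-2-ene-1,4-dione, C3 OH, C4 OSitBuMe2; drawn open, both C1 epimers, the cis epimer resting partly as the C3–O–C12 lactol | O=CC1C[C@H](O)[C@H](O[Si](C)(C)C(C)(C)C)C(C)(C)[C@@]12C(=O)C(C)=CC(=O)C2 | intermediate
15 | pyrrolidine enamine of 14 (C12=C1) | C1CCN(C1)C=C2C[C@H](O)[C@H](O[Si](C)(C)C(C)(C)C)C(C)(C)[C@@]23C(=O)C(C)=CC(=O)C3 | intermediate (not isolated)
16 | bridged diketone hydroxy aldehyde, key-step product: ring A fused at C1–C6 to a bicyclo[2.2.1]heptane-2,5-dione (C8=O, C11=O, C1 the one-carbon bridge), formyl C12 over C7–C8, C2 over C10–C11, C10 methyl endo; drawn open, rests as the C3–O–C12 lactol | O=C[C@]12C[C@H](O)[C@H](O[Si](C)(C)C(C)(C)C)C(C)(C)[C@]13CC(=O)[C@H]2[C@@H](C)C3=O | intermediate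
17 | bridged diketone diol (C12 OH, C3 OH) | OC[C@]12C[C@H](O)[C@H](O[Si](C)(C)C(C)(C)C)C(C)(C)[C@]13CC(=O)[C@H]2[C@@H](C)C3=O | intermediate
18 | bis(triethylsilyl) ether of 17 (C12 and C3 oxygens) | CC[Si](CC)(CC)OC[C@]12C[C@H](O[Si](CC)(CC)CC)[C@H](O[Si](C)(C)C(C)(C)C)C(C)(C)[C@]13CC(=O)[C@H]2[C@@H](C)C3=O | intermediate
19 | C8 exo-alcohol, C11 ketone, C10 methyl exo | CC[Si](CC)(CC)OC[C@]12C[C@H](O[Si](CC)(CC)CC)[C@H](O[Si](C)(C)C(C)(C)C)C(C)(C)[C@]13C[C@H](O)[C@H]2[C@H](C)C3=O | intermediate
20 | C8 exo-methanesulfonate of 19 | CC[Si](CC)(CC)OC[C@]12C[C@H](O[Si](CC)(CC)CC)[C@H](O[Si](C)(C)C(C)(C)C)C(C)(C)[C@]13C[C@H](OS(C)(=O)=O)[C@H]2[C@H](C)C3=O | intermediate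
21 | cyclopropyl ketone (C8–C9–C10 cyclopropane closed, C11=O) | CC[Si](CC)(CC)OC[C@]12C[C@H](O[Si](CC)(CC)CC)[C@H](O[Si](C)(C)C(C)(C)C)C(C)(C)[C@]13C[C@@H]1[C@H]2[C@]1(C)C3=O | intermediate
22 | C11 carbinol, hydroxyl on the C2 side (epimer of the target at C11) | CC[Si](CC)(CC)OC[C@]12C[C@H](O[Si](CC)(CC)CC)[C@H](O[Si](C)(C)C(C)(C)C)C(C)(C)[C@]13C[C@@H]1[C@H]2[C@]1(C)[C@@H]3O | intermediate
23 | C11 methanesulfonate of 22 | CC[Si](CC)(CC)OC[C@]12C[C@H](O[Si](CC)(CC)CC)[C@H](O[Si](C)(C)C(C)(C)C)C(C)(C)[C@]13C[C@@H]1[C@H]2[C@]1(C)[C@@H]3OS(C)(=O)=O | intermediate (not isolated)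
24 | C11 acetate, acetoxy on the C7 side, three silyl ethers | CC[Si](CC)(CC)OC[C@]12C[C@H](O[Si](CC)(CC)CC)[C@H](O[Si](C)(C)C(C)(C)C)C(C)(C)[C@]13C[C@@H]1[C@H]2[C@]1(C)[C@H]3OC(C)=O | intermediate
25 | triol monoacetate (C12 OH, C3 OH, C4 OH, C11 OAc) | OC[C@]12C[C@H](O)[C@H](O)C(C)(C)[C@]13C[C@@H]1[C@H]2[C@]1(C)[C@H]3OC(C)=O | intermediate
26 | CNP0111873.1 | CC(=O)OC[C@]12C[C@H](O)[C@H](OC(C)=O)C(C)(C)[C@]13C[C@@H]1[C@H]2[C@]1(C)[C@H]3OC(C)=O | target

**Summary and risks**

Total step count: 20. Longest linear sequence: 20 steps, from 1.

Steps most likely to fail: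

1. Step 11. The enamine may form too slowly at the hindered α-branched aldehyde, or the strained bridge closure may lose to reversible addition of the amine to the enedione or to closure through the other ring-A chair.

2. Step 8. Attack through the crowded ortho carbon may be outrun by intermolecular opening of the epoxide, or the arene may present the wrong face, so that the spiro centre C6 forms with poor selectivity. Fallback, from 9 back to 14 (replacing steps 7–10) by a palladium-catalysed allylic dearomatisation in which a chiral ligand chooses the arene face: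
   - cross-metathesis of 9 with (Z)-but-2-ene-1,4-diyl dimethyl dicarbonate (second-generation Grubbs catalyst, CH2Cl2, 40 °C) gives the (E)-allylic methyl carbonate F1;
   - zerovalent palladium (Pd2(dba)3 with the trans-N,N'-bis(2-diphenylphosphinobenzoyl)cyclohexane-1,2-diamine enantiomer required for the drawn C6 configuration, THF, rt) ionises it, the methoxide released with CO2 cleaves the aryl silyl ether, and C6 attacks the internal allyl terminus C1 to give the vinyl spirodienone F2;
   - 1 M aqueous HCl in THF hydrolyses the enol ether and the C3 silyl ether to the vinyl enedione F3;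
   - ozonolysis of the terminal vinyl group (O3, CH2Cl2/MeOH, −78 °C; then Me2S), which is far more electron-rich than the ring alkene flanked by two carbonyls, gives 14.

3. Step 14. The C10 epimers may interconvert too slowly to feed the reducible epimer, so that the hydride does not react or attacks C11. Fallback, from 18 back to 21 (replacing steps 14–16), which makes C10 planar before C8 is reduced:
   - kinetic enol silylation of the C8 ketone (LiN(iPr)2, Me3SiCl, THF, −78 °C) gives the C7=C8 trimethylsilyl enol ether F4;
   - tBuMe2SiOTf and Et3N in CH2Cl2 convert the C11 ketone, enolisable only toward C10, into its silyl enol ether, giving the bis(enol ether) F5;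
   - K2CO3 in MeOH at 0 °C cleaves only the trimethylsilyl enol ether to the C8 ketone F6;
   - NaBH4 in MeOH/THF reduces C8 from the now unobstructed endo face to the exo alcohol F7;
   - MsCl and Et3N give the methanesulfonate F8;
   - CsF in MeCN unmasks the C11 enolate, which closes the cyclopropane, and the route is rejoined at 21.

**Further compounds**

F1 | step 8 | (E)-allylic methyl carbonate from cross-metathesis of 9 | COC(=O)OC/C=C/C[C@H](O[Si](CC)(CC)CC)[C@H](O[Si](C)(C)C(C)(C)C)C(C)(C)c1cc(OC)cc(C)c1O[Si](CC)(CC)CC
F2 | step 8 | vinyl spirodienone (vinyl on C1, C3 OSiEt3, C4 OSitBuMe2, C11 carbonyl trans to the silyloxy groups) | C=CC1C[C@H](O[Si](CC)(CC)CC)[C@H](O[Si](C)(C)C(C)(C)C)C(C)(C)[C@@]12C(=O)C(C)=CC(OC)=C2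
F3 | step 8 | vinyl enedione with free C3 hydroxyl | C=CC1C[C@H](O)[C@H](O[Si](C)(C)C(C)(C)C)C(C)(C)[C@@]12C(=O)C(C)=CC(=O)C2
F4 | step 14 | C7=C8 trimethylsilyl enol ether of 18 | CC[Si](CC)(CC)OC[C@]12C[C@H](O[Si](CC)(CC)CC)[C@H](O[Si](C)(C)C(C)(C)C)C(C)(C)[C@]13C=C(O[Si](C)(C)C)[C@H]2[C@@H](C)C3=O
F5 | step 14 | bis(enol ether): C7=C8 trimethylsilyl and C10=C11 tert-butyldimethylsilyl enol ethers | CC[Si](CC)(CC)OC[C@]12C[C@H](O[Si](CC)(CC)CC)[C@H](O[Si](C)(C)C(C)(C)C)C(C)(C)[C@]13C=C(O[Si](C)(C)C)[C@H]2C(C)=C3O[Si](C)(C)C(C)(C)C
F6 | step 14 | C8 ketone with C10=C11 tert-butyldimethylsilyl enol ether | CC[Si](CC)(CC)OC[C@]12C[C@H](O[Si](CC)(CC)CC)[C@H](O[Si](C)(C)C(C)(C)C)C(C)(C)[C@]13CC(=O)[C@H]2C(C)=C3O[Si](C)(C)C(C)(C)C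
F7 | step 14 | C8 exo-alcohol with C10=C11 silyl enol ether | CC[Si](CC)(CC)OC[C@]12C[C@H](O[Si](CC)(CC)CC)[C@H](O[Si](C)(C)C(C)(C)C)C(C)(C)[C@]13C[C@H](O)[C@H]2C(C)=C3O[Si](C)(C)C(C)(C)C
F8 | step 14 | C8 exo-methanesulfonate with C10=C11 silyl enol ether | CC[Si](CC)(CC)OC[C@]12C[C@H](O[Si](CC)(CC)CC)[C@H](O[Si](C)(C)C(C)(C)C)C(C)(C)[C@]13C[C@H](OS(C)(=O)=O)[C@H]2C(C)=C3O[Si](C)(C)C(C)(C)C
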